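## The problem

Target 22 is achiral. It is a 2,5-dihydroxy-1,4-naphthoquinone (ring C is the quinone ring C1–C4, ring B the benzenoid ring C5–C8) whose ring B carries three adjacent groups: OH at C5, a 2,4-dihydroxy-6-methylbenzoyl group (ring A) at C6, and a (4-hydroxy-2-oxo-2H-pyran-6-yl)methyl group at C7. With no stereocentre to set and none that could steer another, the synthesis is a matter of regiochemistry and of timing the functional groups. Two placements must be secured: the C2 hydroxyl has to lie on the C1 side of ring C, remote from the C5 hydroxyl, and the three ring B substituents have to be contiguous in the order O, C(=O)Ar, CH2. The C6 carbonyl is a tetra-ortho-substituted diaryl ketone, which is out of reach of acylation chemistry and is best reached by adding an aryl metal to an aldehyde and oxidising. Five acidic hydroxyls, a redox-active hydroxyquinone and a base-labile hydroxypyranone would not survive organolithium, chromium carbonyl or palladium chemistry. They therefore travel as methyl ethers, with the quinone as its hydroquinone ether, and are uncovered last. The feature that opens the molecule is ring C itself: oxygen at C1, C2 and C4 and hydrogen at C3 is the pattern left by a carbene carbon (C4), a terminal alkyne (C3, C2) and carbon monoxide (C1). The C5 oxygen occupies one ortho position of the aryl group, so ring closure can only reach C8a, which also fixes C2–O relative to C5–O.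

## Retrosynthesis

**22 from 21.** The five O–CH3 bonds of quinone 21 are cut (ring A twice, C5, the quinone enol ether at C2, the pyranone enol ether). One Lewis acid should remove all of them: three sit ortho or peri to a carbonyl and two are vinylogous esters. 21 is no simpler in skeleton, but every acidic proton is masked.

**21 from 20.** The quinone is traced to the 1,2,4,5-tetramethoxynaphthalene 20. This cut is preferred to carrying a quinone through metal chemistry. It asks only that the oxidant choose the 1,2,4-trioxygenated ring over the acyl-deactivated ring A. The para- and the ortho-quinone that could arise both end as the same hydroxyquinone after demethylation.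

**20 from 16 and 18.** The C7–CH2 bond is cut, giving aryl chloride 16 and bromide 18, which is one bromination from commercial pyranone 17. The neighbouring cut, CH2–pyranone, would need a benzylic alcohol carried as a silyl ether and then turned into a bromide and a zinc reagent next to a ketone, plus a 6-halopyranone of doubtful availability. The chlorine of 16 is inert to every earlier step, and the ortho carbonyl activates it for oxidative addition. The forward reaction is a Negishi coupling through zinc reagent 19.

**16 from 14.** The ketone is taken back through carbinol 15 to silyl ether 14. A ketone cannot be present when the aryllithium for the carbene is made, and the carbinol is what the aryl–carbon bond formation gives anyway. The price is one silylation, one desilylation and one oxidation.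

**14 from 12.** The C2–O bond is traced to the C2–B bond of 12 through catechol 13, and the two O-methyl groups to iodomethane. Boron is the only C2 substituent that both directs the benzannulation and becomes oxygen under mild conditions.

**12 from 9 and 10.** The bonds C4–C3, C2–C1 and C1–C8a are cut, opening ring C into carbene complex 9, ethynylboronate 10 and one CO ligand. This removes a whole ring with three oxygen-bearing carbons and leaves a tetrasubstituted benzene. The forward step must place boron at C2 and close at C8a.

**9 from 5 and 6.** The bond between the aryl carbon and the carbene carbon is cut. Bromide 5 is lithiated to 7, which adds to Cr(CO)6 (6) to give acylchromate 8, and 8 is O-methylated. This is shorter than building a benzoic acid and its chloride.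

**5 from 1 and 2.** After removal of the silyl group (4), the aryl–CH(OH) bond is cut to give 2-bromo-5-chloroanisole 1 and aldehyde 2, both commercial. The proton of 1 between OMe and Cl is the only one flanked by two acidifying groups. One metalation to 3 and addition to 2 therefore sets the whole 1,2,3,4-pattern, with chlorine as co-director and later coupling handle and bromine as the carbene handle.

## Roads not taken

**Alternative 1: dehydro-Diels–Alder cascade to ring B and a lactone.**
- **Cut:** C4a–C5 and C6–C7 of ring B, together with the lactone ring.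
- **Forward step:** heating the propargyl ester A1 lets the arylalkyne act as diene toward the tethered silylpropiolate, and a hydrogen shift gives the naphthofuranone A2.
- **Merits:** it is thermal and metal-free, starts from very simple pieces, and delivers the C6 carbon (as carbonyl) and the C7 carbon (as CH2–O) differentiated in one step. In those respects it is better than the chosen plan.
- **Weak points:**
  - A2 has silicon at C5, not oxygen. A trimethylsilyl group flanked by a peri methoxy group and a lactone carbonyl has no dependable conversion to a phenol, and electrophiles would attack the free positions of the electron-rich ring first.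
  - Ring A would have to be added to the lactone carbonyl of A2 as a di-ortho-substituted aryl nucleophile next to that silyl group.
  - The C7 carbon arrives as C–O and must still be turned into C–C.
- **Comparison:** the chosen plan sets against the metal-free step the C5 oxygen present from the first step, the ketone carbon joined to ring A by an aldehyde addition, and a C7 chloride that couples directly.

**Alternative 2: naphthalyne acyl-alkylation.**
- **Cut:** C7–CH2 and C6–C(=O).
- **Forward step:** fluoride releases the 6,7-naphthalyne from silyl triflate A3, and β-keto ester A4 adds across it with cleavage of its CH2–C(=O) bond to give arylacetate A5.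
- **Merits:** this is the most convergent road. Ring A, the ketone at its final oxidation level and the C7 methylene arrive together, and A5 is already the acyl donor for a pyranone. No carbinol has to be protected and oxidised, and no chromium is used. On convergence it is better than the chosen plan.
- **Weak points:**
  - A3 is a hexasubstituted, tetraoxygenated naphthalene. Ring C still has to be made by some benzannulation, and a silyl group and a triflate have to be placed on ring B only to be thrown away.
  - Regiochemistry at the aryne rests on the C5 methoxy group alone.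
  - The acyl transfer needs the aryl anion to attack a ketone flanked by the two ortho substituents of ring A, so plain C-arylation without insertion is a likely diversion.
- **Comparison:** the chosen plan sets against it a key step that builds ring C itself, and a hindered C–C bond formed on an aldehyde.

**Alternative 3: ring A by cycloaddition of a bis(silyloxy)diene to an ynone.**
- **Cut:** C1'–C2' and C5'–C6' of ring A.
- **Forward step:** diene A7 adds to naphthyl butynone A6, and loss of methanol and the silyl groups gives the free resorcinol A8.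
- **Merits:** ring A is formed with unambiguous placement of OH and CH3 and needs no ether cleavage, so the end game has two fewer methyl ethers. That is an advantage over the chosen plan.
- **Weak points:**
  - A6 presupposes the whole naphthalene with an acyl group at the hindered C6, so ring C and the contiguous ring B pattern remain unsolved.
  - The key step is spent on the one ring that can be bought as aldehyde 2.
  - A6 is a hindered internal ynone and a slow dienophile.
  - The free resorcinol of A8 would not survive oxidation to the quinone without reprotection.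
- **Comparison:** the chosen plan sets against the milder end game a commercial ring A and a key step that solves the oxygenation of ring C.

Key step: step 4

Assumption: 22 is taken as the 2-hydroxy-1,4-dione tautomer of its SMILES. The benzhydryl carbon of 4, 5, 7–9 and 11–15 is a stereocentre that is carried as the racemate and removed in step 8.

## Route

Step 1
Reactants: 1 2-bromo-5-chloroanisole; 2 2,4-dimethoxy-6-methylbenzaldehyde
Product: 4 rac-(3-bromo-6-chloro-2-methoxyphenyl)(2,4-dimethoxy-6-methylphenyl)methanol, via aryllithium 3 (not isolated)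
Conditions: lithium 2,2,6,6-tetramethylpiperidide (LiTMP, from the amine and n-BuLi), THF, −78 °C; then 2, −78 → −40 °C; aq. NH4Cl
Reagents that add atoms: none
Why: Directed ortho-metalation followed by 1,2-addition; the proton between OMe and Cl is the most acidic and is guided by Li–O coordination, the amide base leaves C–Br alone, and at −78 °C the ortho-chloroaryllithium does not lose LiCl; addition of a di-ortho-substituted aryllithium to a di-ortho-substituted benzaldehyde is the usual entry to tetra-ortho-substituted benzophenones, and the new stereocentre forms without control because it is erased in step 8.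

Step 2
Reactants: 4 rac-(3-bromo-6-chloro-2-methoxyphenyl)(2,4-dimethoxy-6-methylphenyl)methanol
Product: 5 rac-[(3-bromo-6-chloro-2-methoxyphenyl)(2,4-dimethoxy-6-methylphenyl)methoxy]triethylsilane
Conditions: Et3SiOTf, 2,6-lutidine, CH2Cl2, −78 → 0 °C
Reagents that add atoms: triethylsilyl trifluoromethanesulfonate, CC[Si](CC)(CC)OS(=O)(=O)C(F)(F)F
Why: Silylation of a hindered secondary alcohol with a silyl triflate and a hindered base; the buffered medium should prevent ionisation of the electron-rich carbinol, and the ether keeps the future ketone at the alcohol level through the organolithium step.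

Step 3
Reactants: 5 rac-[(3-bromo-6-chloro-2-methoxyphenyl)(2,4-dimethoxy-6-methylphenyl)methoxy]triethylsilane; 6 hexacarbonylchromium
Product: 9 rac-pentacarbonyl[{4-chloro-3-[(2,4-dimethoxy-6-methylphenyl)(triethylsilyloxy)methyl]-2-methoxyphenyl}(methoxy)methylidene]chromium, via aryllithium 7 (not isolated), via lithium acylchromate 8 (not isolated)
Conditions: t-BuLi (2 equiv), Et2O, −78 °C; Cr(CO)6, −78 °C → rt; then Me3OBF4, CH2Cl2, 0 °C
Reagents that add atoms: trimethyloxonium tetrafluoroborate, C[O+](C)C.F[B-](F)(F)F
Why: Fischer carbene synthesis; bromine–lithium exchange ortho to OMe is much faster than attack on C–Cl or the silyl ether, the aryllithium adds to a CO ligand to give the acylchromate, and the hard oxonium salt alkylates it on oxygen.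

Step 4
Reactants: 9 rac-pentacarbonyl[{4-chloro-3-[(2,4-dimethoxy-6-methylphenyl)(triethylsilyloxy)methyl]-2-methoxyphenyl}(methoxy)methylidene]chromium; 10 2-ethynyl-4,4,5,5-tetramethyl-1,3,2-dioxaborolane
Product: 12 rac-7-chloro-6-[(2,4-dimethoxy-6-methylphenyl)(triethylsilyloxy)methyl]-4,5-dimethoxy-2-(4,4,5,5-tetramethyl-1,3,2-dioxaborolan-2-yl)naphthalen-1-ol, via tricarbonylchromium naphthol complex 11 (not isolated)
Conditions: 10 (3 equiv), THF, 50 °C, Ar; then air, rt
Reagents that add atoms: none
Why: Dötz benzannulation, the formal (3+2+1) union of an aryl(alkoxy)carbene chromium complex, an alkyne and one CO ligand; the closest known case is the reaction of aryl(methoxy)carbene complexes with alkynylboronic esters to give 2-boryl-4-methoxy-1-naphthols. Thermal loss of a cis CO from 9 lets 10 bind and insert into the Cr=C bond to give a vinylcarbene, and CO insertion then gives a chromium-bound vinylketene. Ring C closes by 6π-electrocyclisation onto the aryl ortho carbon C8a (bonds C4–C3, C2–C1 and C1–C8a), and tautomerisation gives the naphthol as its Cr(CO)3 complex 11, which air frees as 12. No stereocentre is formed and the racemic benzhydryl centre is a spectator. Two selectivities are needed: the boron-bearing alkyne carbon must end next to the CO-derived C1, which is the normal fate of the substituted carbon of a terminal alkyne and is also the preference reported for boryl groups in internal alkynylboronates, so size and the boron effect point the same way; and closure must reach C8a, which is certain because the other ortho position carries the C5 methoxy group. The aryl chloride, silyl ether and methyl ethers are inert under the neutral conditions, and an ethereal solvent at moderate temperature favours the phenol over indene or furan side paths.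

Step 5
Reactants: 12 rac-7-chloro-6-[(2,4-dimethoxy-6-methylphenyl)(triethylsilyloxy)methyl]-4,5-dimethoxy-2-(4,4,5,5-tetramethyl-1,3,2-dioxaborolan-2-yl)naphthalen-1-ol
Product: 13 rac-7-chloro-6-[(2,4-dimethoxy-6-methylphenyl)(triethylsilyloxy)methyl]-4,5-dimethoxynaphthalene-1,2-diol
Conditions: NaBO3·4H2O, THF/H2O, rt, Ar; Na2S2O4 work-up
Reagents that add atoms: sodium perborate, [Na+].[O-]OB=O
Why: Oxidation of an arylboronic ester by perborate (aryl shift from boron to oxygen, then hydrolysis); the mild reagent spares the silyl ether, and the reductive work-up keeps the oxidisable catechol reduced until it is methylated at once.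

Step 6
Reactants: 13 rac-7-chloro-6-[(2,4-dimethoxy-6-methylphenyl)(triethylsilyloxy)methyl]-4,5-dimethoxynaphthalene-1,2-diol
Product: 14 rac-[(3-chloro-1,5,6,8-tetramethoxynaphthalen-2-yl)(2,4-dimethoxy-6-methylphenyl)methoxy]triethylsilane
Conditions: MeI, K2CO3, acetone, reflux, Ar
Reagents that add atoms: iodomethane, CI
Why: Williamson ether synthesis on both phenols; it locks the air-sensitive hydroxyhydroquinone as a stable tetramethyl ether for the steps that follow.

Step 7
Reactants: 14 rac-[(3-chloro-1,5,6,8-tetramethoxynaphthalen-2-yl)(2,4-dimethoxy-6-methylphenyl)methoxy]triethylsilane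
Product: 15 rac-(3-chloro-1,5,6,8-tetramethoxynaphthalen-2-yl)(2,4-dimethoxy-6-methylphenyl)methanol
Conditions: Bu4NF, THF, 0 °C → rt
Reagents that add atoms: none
Why: Fluoride cleavage of a silyl ether, driven by the Si–F bond; nothing else in 14 reacts with fluoride.

Step 8
Reactants: 15 rac-(3-chloro-1,5,6,8-tetramethoxynaphthalen-2-yl)(2,4-dimethoxy-6-methylphenyl)methanol
Product: 16 (3-chloro-1,5,6,8-tetramethoxynaphthalen-2-yl)(2,4-dimethoxy-6-methylphenyl)methanone
Conditions: Dess–Martin periodinane, NaHCO3, CH2Cl2, rt
Reagents that add atoms: none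
Why: Dess–Martin oxidation of a hindered diaryl carbinol, the standard second half of the route to tetra-ortho-substituted benzophenones; it removes the only stereocentre and does not touch the methoxyarenes.

Step 9
Reactants: 17 4-methoxy-6-methyl-2H-pyran-2-one
Product: 18 6-(bromomethyl)-4-methoxy-2H-pyran-2-one
Conditions: NBS, AIBN (cat.), PhCF3, reflux
Reagents that add atoms: N-bromosuccinimide, O=C1CCC(=O)N1Br
Why: Wohl–Ziegler bromination; the radical at the 6-methyl group is allylic and conjugated with the pyranone, whereas the ring positions react only by ionic bromination.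

Step 10
Reactants: 16 (3-chloro-1,5,6,8-tetramethoxynaphthalen-2-yl)(2,4-dimethoxy-6-methylphenyl)methanone; 18 6-(bromomethyl)-4-methoxy-2H-pyran-2-one
Product: 20 6-{[3-(2,4-dimethoxy-6-methylbenzoyl)-4,5,7,8-tetramethoxynaphthalen-2-yl]methyl}-4-methoxy-2H-pyran-2-one, via pyranonylmethylzinc bromide 19 (not isolated)
Conditions: 18, Zn dust, LiCl, THF, 0 °C → rt; then 16, Pd(OAc)2 (5 mol %), SPhos (10 mol %), THF, 50 °C
Reagents that add atoms: none
Why: Negishi coupling of a benzylic-type zinc halide with an aryl chloride; zinc inserts readily into the allylic C–Br bond, zerovalent palladium adds to the C–Cl bond activated by the ortho carbonyl, the biaryl phosphine copes with the ortho substituent, and neither the hindered ketone nor the lactone reacts with an organozinc.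

Step 11
Reactants: 20 6-{[3-(2,4-dimethoxy-6-methylbenzoyl)-4,5,7,8-tetramethoxynaphthalen-2-yl]methyl}-4-methoxy-2H-pyran-2-one
Product: 21 6-{[3-(2,4-dimethoxy-6-methylbenzoyl)-4,7-dimethoxy-5,8-dioxo-5,8-dihydronaphthalen-2-yl]methyl}-4-methoxy-2H-pyran-2-one
Conditions: (NH4)2Ce(NO3)6, MeCN/H2O, 0 °C
Reagents that add atoms: water, O
Why: Oxidative demethylation of a para-dimethoxyarene by tetravalent cerium; the 1,2,4-trimethoxy ring is by far the most electron-rich, ring A is meta-dioxygenated and acyl-deactivated, and any 4-methoxy-1,2-quinone formed alongside converges on the same product in step 12.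

Step 12
Reactants: 21 6-{[3-(2,4-dimethoxy-6-methylbenzoyl)-4,7-dimethoxy-5,8-dioxo-5,8-dihydronaphthalen-2-yl]methyl}-4-methoxy-2H-pyran-2-one
Product: 22 6-(2,4-dihydroxy-6-methylbenzoyl)-2,5-dihydroxy-7-[(4-hydroxy-2-oxo-2H-pyran-6-yl)methyl]naphthalene-1,4-dione
Conditions: BBr3 (excess), CH2Cl2, −78 °C → rt; then H2O
Reagents that add atoms: none
Why: Lewis acid ether cleavage (boron binds oxygen, bromide attacks methyl); the ethers ortho or peri to a carbonyl are cleaved fastest through chelation, and the quinone and pyranone enol ethers are vinylogous esters whose boron-complexed forms are good methyl donors.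

## Compound list

1 | 2-bromo-5-chloroanisole (1-bromo-4-chloro-2-methoxybenzene) | COc1cc(Cl)ccc1Br | starting material
2 | 2,4-dimethoxy-6-methylbenzaldehyde | Cc1cc(OC)cc(OC)c1C=O | starting material
3 | (3-bromo-6-chloro-2-methoxyphenyl)lithium | [Li]c1c(OC)c(Br)ccc1Cl | intermediate (not isolated)
4 | rac-(3-bromo-6-chloro-2-methoxyphenyl)(2,4-dimethoxy-6-methylphenyl)methanol | COc1c(Br)ccc(Cl)c1C(O)c1c(C)cc(OC)cc1OC | intermediate
5 | rac-[(3-bromo-6-chloro-2-methoxyphenyl)(2,4-dimethoxy-6-methylphenyl)methoxy]triethylsilane | COc1c(Br)ccc(Cl)c1C(O[Si](CC)(CC)CC)c1c(C)cc(OC)cc1OC | intermediate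
6 | hexacarbonylchromium, Cr(CO)6 | O=C=[Cr](=C=O)(=C=O)(=C=O)(=C=O)=C=O | starting material
7 | rac-{4-chloro-3-[(2,4-dimethoxy-6-methylphenyl)(triethylsilyloxy)methyl]-2-methoxyphenyl}lithium | [Li]c1ccc(Cl)c(C(O[Si](CC)(CC)CC)c2c(C)cc(OC)cc2OC)c1OC | intermediate (not isolated)
8 | rac-lithium pentacarbonyl[{4-chloro-3-[(2,4-dimethoxy-6-methylphenyl)(triethylsilyloxy)methyl]-2-methoxyphenyl}(oxido)methylidene]chromate | [Li+].[O-]C(=[Cr](=C=O)(=C=O)(=C=O)(=C=O)=C=O)c1ccc(Cl)c(C(O[Si](CC)(CC)CC)c2c(C)cc(OC)cc2OC)c1OC | intermediate (not isolated)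
9 | rac-pentacarbonyl[{4-chloro-3-[(2,4-dimethoxy-6-methylphenyl)(triethylsilyloxy)methyl]-2-methoxyphenyl}(methoxy)methylidene]chromium | COC(=[Cr](=C=O)(=C=O)(=C=O)(=C=O)=C=O)c1ccc(Cl)c(C(O[Si](CC)(CC)CC)c2c(C)cc(OC)cc2OC)c1OC | intermediate
10 | 2-ethynyl-4,4,5,5-tetramethyl-1,3,2-dioxaborolane | C#CB1OC(C)(C)C(C)(C)O1 | starting material
11 | rac-tricarbonyl(η6-naphthol 12)chromium, the metal bound to the new ring (written as two parts) | COc1cc(B2OC(C)(C)C(C)(C)O2)c(O)c2cc(Cl)c(C(O[Si](CC)(CC)CC)c3c(C)cc(OC)cc3OC)c(OC)c12.O=C=[Cr](=C=O)=C=O | intermediate (not isolated)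
12 | rac-7-chloro-6-[(2,4-dimethoxy-6-methylphenyl)(triethylsilyloxy)methyl]-4,5-dimethoxy-2-(4,4,5,5-tetramethyl-1,3,2-dioxaborolan-2-yl)naphthalen-1-ol | COc1cc(B2OC(C)(C)C(C)(C)O2)c(O)c2cc(Cl)c(C(O[Si](CC)(CC)CC)c3c(C)cc(OC)cc3OC)c(OC)c12 | intermediate
13 | rac-7-chloro-6-[(2,4-dimethoxy-6-methylphenyl)(triethylsilyloxy)methyl]-4,5-dimethoxynaphthalene-1,2-diol | COc1cc(O)c(O)c2cc(Cl)c(C(O[Si](CC)(CC)CC)c3c(C)cc(OC)cc3OC)c(OC)c12 | intermediate
14 | rac-[(3-chloro-1,5,6,8-tetramethoxynaphthalen-2-yl)(2,4-dimethoxy-6-methylphenyl)methoxy]triethylsilane | COc1cc(OC)c(OC)c2cc(Cl)c(C(O[Si](CC)(CC)CC)c3c(C)cc(OC)cc3OC)c(OC)c12 | intermediate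
15 | rac-(3-chloro-1,5,6,8-tetramethoxynaphthalen-2-yl)(2,4-dimethoxy-6-methylphenyl)methanol | COc1cc(OC)c(OC)c2cc(Cl)c(C(O)c3c(C)cc(OC)cc3OC)c(OC)c12 | intermediate
16 | (3-chloro-1,5,6,8-tetramethoxynaphthalen-2-yl)(2,4-dimethoxy-6-methylphenyl)methanone | COc1cc(OC)c(OC)c2cc(Cl)c(C(=O)c3c(C)cc(OC)cc3OC)c(OC)c12 | intermediate
17 | 4-methoxy-6-methyl-2H-pyran-2-one | COc1cc(C)oc(=O)c1 | starting material
18 | 6-(bromomethyl)-4-methoxy-2H-pyran-2-one | COc1cc(CBr)oc(=O)c1 | intermediate
19 | [(4-methoxy-2-oxo-2H-pyran-6-yl)methyl]zinc bromide | COc1cc(C[Zn]Br)oc(=O)c1 | intermediate (not isolated)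
20 | 6-{[3-(2,4-dimethoxy-6-methylbenzoyl)-4,5,7,8-tetramethoxynaphthalen-2-yl]methyl}-4-methoxy-2H-pyran-2-one | COc1cc(Cc2cc3c(OC)c(OC)cc(OC)c3c(OC)c2C(=O)c2c(C)cc(OC)cc2OC)oc(=O)c1 | intermediate
21 | 6-{[3-(2,4-dimethoxy-6-methylbenzoyl)-4,7-dimethoxy-5,8-dioxo-5,8-dihydronaphthalen-2-yl]methyl}-4-methoxy-2H-pyran-2-one | COC1=CC(=O)c2c(OC)c(C(=O)c3c(C)cc(OC)cc3OC)c(Cc3cc(OC)cc(=O)o3)cc2C1=O | intermediate
22 | 6-(2,4-dihydroxy-6-methylbenzoyl)-2,5-dihydroxy-7-[(4-hydroxy-2-oxo-2H-pyran-6-yl)methyl]naphthalene-1,4-dione | Cc1cc(O)cc(O)c1C(=O)c1c(Cc2cc(O)cc(=O)o2)cc2c(c1O)C(=O)C=C(O)C2=O | target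

## Step count and the least certain steps

Total: 12 steps. The longest linear sequence is 11 steps (steps 1–8 and 10–12, from 1). Step 9 prepares the coupling partner 18.

**Step 4 (key step).** The alkyne may insert the other way round and put boron at C3. Closure may occur without CO insertion and give a five-membered ring. The boryl alkyne or the product may lose boron by protonolysis. The fallback keeps the benzannulation but brings in the C2 oxygen afterwards. It sets out from 9: heating with ethynyltrimethylsilane F1 should give the 2-silyl naphthol, 7-chloro-6-[(2,4-dimethoxy-6-methylphenyl)(triethylsilyloxy)methyl]-4,5-dimethoxy-2-(trimethylsilyl)naphthalen-1-ol F2, in which the position of silicon does not matter. Carbon-to-oxygen silyl transfer and methanolysis (K2CO3, MeOH) would leave the naphthol with free C2–H, 7-chloro-6-[(2,4-dimethoxy-6-methylphenyl)(triethylsilyloxy)methyl]-4,5-dimethoxynaphthalen-1-ol F3. Oxidation with 2-iodoxybenzoic acid in DMF, which delivers oxygen to the only free ortho position of a phenol, should give the ortho-quinone, 7-chloro-6-[(2,4-dimethoxy-6-methylphenyl)(triethylsilyloxy)methyl]-4,5-dimethoxynaphthalene-1,2-dione F4. Reduction with Na2S2O4 comes back to the route at 13.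

**Step 1.** Metalation may stray to the position ortho to bromine with migration of the halogen, the ortho-chloroaryllithium may lose LiCl to an aryne, or the hindered addition may stall. The fallback reverses the polarity and does not start from a numbered compound: it replaces 1 and 2 by commercial 2-bromo-5-chlorophenol F5 and 2-bromo-1,5-dimethoxy-3-methylbenzene F8. Magnesium-mediated ortho-formylation of F5 (MgCl2, Et3N, paraformaldehyde, MeCN, reflux) can only reach the one free ortho position and should give 3-bromo-6-chloro-2-hydroxybenzaldehyde F6. Methylation (MeI, K2CO3) gives 3-bromo-6-chloro-2-methoxybenzaldehyde F7. Bromine–lithium exchange on F8 (n-BuLi, THF, −78 °C) gives (2,4-dimethoxy-6-methylphenyl)lithium F9, and its addition to F7 at −78 °C comes back to the route at 4.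

**Step 3.** Exchange may be incomplete or be followed by deprotonation at the benzhydryl carbon, and the hindered acylchromate may alkylate poorly. The fallback makes the acylchromate from an acid chloride and sets out from 5. Palladium-catalysed methoxycarbonylation of the C–Br bond (Pd(OAc)2, Xantphos, CO, MeOH, Et3N) should give methyl 4-chloro-3-[(2,4-dimethoxy-6-methylphenyl)(triethylsilyloxy)methyl]-2-methoxybenzoate F10. Saponification (LiOH) gives the benzoic acid F11, and 1-chloro-N,N,2-trimethylprop-1-en-1-amine under neutral conditions gives the benzoyl chloride F12. K2Cr(CO)5 (from Cr(CO)6 and KC8) at −78 °C then gives the potassium acylchromate F13, and Me3OBF4 comes back to the route at 9.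

**Step 10.** The zinc reagent may couple with itself or react through a ring carbon, and oxidative addition into the hindered, electron-rich C–Cl bond may be slow. The fallback swaps the roles of the partners and sets out from 16. Miyaura borylation (bis(pinacolato)diboron, Pd2(dba)3, XPhos, KOAc, dioxane) should give (2,4-dimethoxy-6-methylphenyl)[1,5,6,8-tetramethoxy-3-(4,4,5,5-tetramethyl-1,3,2-dioxaborolan-2-yl)naphthalen-2-yl]methanone F14. Suzuki–Miyaura coupling of F14 with bromide 18 (Pd(PPh3)4, K3PO4, toluene/H2O) comes back to the route at 20.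

**Step 12.** The pyranone enol ether may resist cleavage, or the lactone may open under the Lewis acid. The fallback builds the pyranone with its hydroxyl free and sets out from 16.
- Palladium-catalysed α-arylation of the lithium enolate of tert-butyl acetate (LiN(SiMe3)2, Pd2(dba)3, P(t-Bu)3) should give tert-butyl 2-[3-(2,4-dimethoxy-6-methylbenzoyl)-4,5,7,8-tetramethoxynaphthalen-2-yl]acetate F15.
- Trifluoroacetic acid gives the arylacetic acid F16.
- Activation with 1,1'-carbonyldiimidazole and reaction with the lithium dienolate of 2,2,6-trimethyl-4H-1,3-dioxin-4-one gives the ketodioxinone F17.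
- Heating in toluene releases the acylketene, which closes to the 4-hydroxypyranone F18.
- BBr3 then cleaves only aryl methyl ethers to give the naphthalenetetrol F19, whose 1,2,4-trihydroxy ring is oxidised by air during work-up. This comes back to the route at 22 and bypasses 18–21.

## Further compounds

F1 | step 4 | ethynyltrimethylsilane | C#C[Si](C)(C)C
F2 | step 4 | rac-7-chloro-6-[(2,4-dimethoxy-6-methylphenyl)(triethylsilyloxy)methyl]-4,5-dimethoxy-2-(trimethylsilyl)naphthalen-1-ol | COc1cc([Si](C)(C)C)c(O)c2cc(Cl)c(C(O[Si](CC)(CC)CC)c3c(C)cc(OC)cc3OC)c(OC)c12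
F3 | step 4 | rac-7-chloro-6-[(2,4-dimethoxy-6-methylphenyl)(triethylsilyloxy)methyl]-4,5-dimethoxynaphthalen-1-ol | COc1ccc(O)c2cc(Cl)c(C(O[Si](CC)(CC)CC)c3c(C)cc(OC)cc3OC)c(OC)c12
F4 | step 4 | rac-7-chloro-6-[(2,4-dimethoxy-6-methylphenyl)(triethylsilyloxy)methyl]-4,5-dimethoxynaphthalene-1,2-dione | COC1=CC(=O)C(=O)c2cc(Cl)c(C(O[Si](CC)(CC)CC)c3c(C)cc(OC)cc3OC)c(OC)c12
F5 | step 1 | 2-bromo-5-chlorophenol | Oc1cc(Cl)ccc1Br
F6 | step 1 | 3-bromo-6-chloro-2-hydroxybenzaldehyde | O=Cc1c(O)c(Br)ccc1Cl
F7 | step 1 | 3-bromo-6-chloro-2-methoxybenzaldehyde | COc1c(Br)ccc(Cl)c1C=O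
F8 | step 1 | 2-bromo-1,5-dimethoxy-3-methylbenzene | COc1cc(OC)cc(C)c1Br
F9 | step 1 | (2,4-dimethoxy-6-methylphenyl)lithium | [Li]c1c(C)cc(OC)cc1OC
F10 | step 3 | rac-methyl 4-chloro-3-[(2,4-dimethoxy-6-methylphenyl)(triethylsilyloxy)methyl]-2-methoxybenzoate | COC(=O)c1ccc(Cl)c(C(O[Si](CC)(CC)CC)c2c(C)cc(OC)cc2OC)c1OC
F11 | step 3 | rac-4-chloro-3-[(2,4-dimethoxy-6-methylphenyl)(triethylsilyloxy)methyl]-2-methoxybenzoic acid | OC(=O)c1ccc(Cl)c(C(O[Si](CC)(CC)CC)c2c(C)cc(OC)cc2OC)c1OC
F12 | step 3 | rac-4-chloro-3-[(2,4-dimethoxy-6-methylphenyl)(triethylsilyloxy)methyl]-2-methoxybenzoyl chloride | ClC(=O)c1ccc(Cl)c(C(O[Si](CC)(CC)CC)c2c(C)cc(OC)cc2OC)c1OC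
F13 | step 3 | rac-potassium pentacarbonyl[{4-chloro-3-[(2,4-dimethoxy-6-methylphenyl)(triethylsilyloxy)methyl]-2-methoxyphenyl}(oxido)methylidene]chromate | [K+].[O-]C(=[Cr](=C=O)(=C=O)(=C=O)(=C=O)=C=O)c1ccc(Cl)c(C(O[Si](CC)(CC)CC)c2c(C)cc(OC)cc2OC)c1OC
F14 | step 10 | (2,4-dimethoxy-6-methylphenyl)[1,5,6,8-tetramethoxy-3-(4,4,5,5-tetramethyl-1,3,2-dioxaborolan-2-yl)naphthalen-2-yl]methanone | COc1cc(OC)c(OC)c2cc(B3OC(C)(C)C(C)(C)O3)c(C(=O)c3c(C)cc(OC)cc3OC)c(OC)c12
F15 | step 12 | tert-butyl 2-[3-(2,4-dimethoxy-6-methylbenzoyl)-4,5,7,8-tetramethoxynaphthalen-2-yl]acetate | CC(C)(C)OC(=O)Cc1cc2c(OC)c(OC)cc(OC)c2c(OC)c1C(=O)c1c(C)cc(OC)cc1OC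
F16 | step 12 | 2-[3-(2,4-dimethoxy-6-methylbenzoyl)-4,5,7,8-tetramethoxynaphthalen-2-yl]acetic acid | OC(=O)Cc1cc2c(OC)c(OC)cc(OC)c2c(OC)c1C(=O)c1c(C)cc(OC)cc1OC
F17 | step 12 | 6-{3-[3-(2,4-dimethoxy-6-methylbenzoyl)-4,5,7,8-tetramethoxynaphthalen-2-yl]-2-oxopropyl}-2,2-dimethyl-4H-1,3-dioxin-4-one | CC1(C)OC(CC(=O)Cc2cc3c(OC)c(OC)cc(OC)c3c(OC)c2C(=O)c2c(C)cc(OC)cc2OC)=CC(=O)O1
F18 | step 12 | 6-{[3-(2,4-dimethoxy-6-methylbenzoyl)-4,5,7,8-tetramethoxynaphthalen-2-yl]methyl}-4-hydroxy-2H-pyran-2-one | Oc1cc(Cc2cc3c(OC)c(OC)cc(OC)c3c(OC)c2C(=O)c2c(C)cc(OC)cc2OC)oc(=O)c1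
F19 | step 12 | 6-{[3-(2,4-dihydroxy-6-methylbenzoyl)-4,5,7,8-tetrahydroxynaphthalen-2-yl]methyl}-4-hydroxy-2H-pyran-2-one | Oc1cc(Cc2cc3c(O)c(O)cc(O)c3c(O)c2C(=O)c2c(C)cc(O)cc2O)oc(=O)c1
A1 | alternative 1 | 3-(2,3,5-trimethoxyphenyl)prop-2-yn-1-yl 3-(trimethylsilyl)prop-2-ynoate | COc1cc(OC)c(OC)c(C#CCOC(=O)C#C[Si](C)(C)C)c1
A2 | alternative 1 | 5,6,8-trimethoxy-9-(trimethylsilyl)naphtho[2,3-c]furan-1(3H)-one | COc1cc(OC)c2c([Si](C)(C)C)c3C(=O)OCc3cc2c1OC
A3 | alternative 2 | 4,5,7,8-tetramethoxy-3-(trimethylsilyl)naphthalen-2-yl trifluoromethanesulfonate | COc1cc(OC)c(OC)c2cc(OS(=O)(=O)C(F)(F)F)c([Si](C)(C)C)c(OC)c12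
A4 | alternative 2 | methyl 3-(2,4-dimethoxy-6-methylphenyl)-3-oxopropanoate | COC(=O)CC(=O)c1c(C)cc(OC)cc1OC
A5 | alternative 2 | methyl 2-[3-(2,4-dimethoxy-6-methylbenzoyl)-4,5,7,8-tetramethoxynaphthalen-2-yl]acetate | COC(=O)Cc1cc2c(OC)c(OC)cc(OC)c2c(OC)c1C(=O)c1c(C)cc(OC)cc1OC
A6 | alternative 3 | 1-[3-({[tert-butyl(dimethyl)silyl]oxy}methyl)-1,5,6,8-tetramethoxynaphthalen-2-yl]but-2-yn-1-one | CC#CC(=O)c1c(CO[Si](C)(C)C(C)(C)C)cc2c(OC)c(OC)cc(OC)c2c1OC
A7 | alternative 3 | 1-methoxy-1,3-bis(trimethylsilyloxy)buta-1,3-diene | COC(O[Si](C)(C)C)=CC(=C)O[Si](C)(C)C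
A8 | alternative 3 | [3-({[tert-butyl(dimethyl)silyl]oxy}methyl)-1,5,6,8-tetramethoxynaphthalen-2-yl](2,4-dihydroxy-6-methylphenyl)methanone | Cc1cc(O)cc(O)c1C(=O)c1c(CO[Si](C)(C)C(C)(C)C)cc2c(OC)c(OC)cc(OC)c2c1OC
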